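**Retrosynthetic overview**

1. The trans C2–C3 oxirane and the cis C4–C5 oxirane on either side of methyl-bearing C4 in the ten-membered ring C1–C10 are an E,Z-1,3-diene in disguise; the target is therefore traced back to a (1Z,2E,4Z)-cyclodecatriene butenolide by late esterification (C8/C13 acetates, C14 senecioate, C9 (S)-2-methylglycidate) and face-selective double epoxidation.
2. The E,Z-diene comes from thermal conrotatory 4π opening of a cis-fused cyclobutene (C2–C3=C4–C5) on an eight-membered ring (C1, C2, C5–C10); cleaving C2–C5 enlarges the ring by two atoms.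
3. The bicyclo[6.2.0] precursor comes from butenolide annulation (O–C6, C7=C11, C12) by intramolecular Horner–Wadsworth–Emmons reaction on a C7 ketone, after Ni/Cr-mediated closure of the eight-membered ring at C9–C10.
4. The open-chain precursor comes from a D-proline cross-aldol (C7–C8), a bromo-Wittig reaction on a lactol (C1=C10), and an enone–ketene acetal [2+2] photocycloaddition on (S)-5-(hydroxymethyl)furanone (source of C6), followed by enol triflate formation and methyl coupling.
5. Ring order: butyrolactone (chiral pool) → cyclobutane → cyclobutene → eight-membered carbocycle → butenolide → ten-membered ring → two oxiranes.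

Key step: step 23

**Remarks on the chemistry**

- Locants C1–C15 are those of the target skeleton (C14 on C10, C13 on C11, C15 = methyl on C4).
- The lactol is an anomeric mixture, and every compound carrying the phosphonoacetate ester is a mixture of epimers at the phosphonate carbon C11; both centres become sp2 later.
- C7 is drawn as expected for the anti-aldol; it is later oxidised, so its configuration has no consequence.
- The furanone, ketene diethyl acetal, (4-methoxybenzyloxy)acetaldehyde, the bromo ylide, ethyl 2-(diethoxyphosphoryl)acrylate and (R)-2-methylglycidol are taken as commercial.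

**Route**

Step 1
Reactants: 1 (S)-5-(hydroxymethyl)furan-2(5H)-one
Product: 2 (S)-5-[(triisopropylsilyloxy)methyl]furan-2(5H)-one
Conditions: i-Pr3SiCl, imidazole, CH2Cl2, 0 °C to rt
Reagents that add atoms: chlorotriisopropylsilane, CC(C)[Si](Cl)(C(C)C)C(C)C
Why: Imidazole-promoted O-silylation masks the primary alcohol (future C7–OH) with a non-aromatic group that does not absorb at the irradiation wavelength and survives the acidic ketal hydrolysis and the enolate step.

Step 2
Reactants: 2 (S)-5-[(triisopropylsilyloxy)methyl]furan-2(5H)-one; 3 1,1-diethoxyethene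
Product: 4 (1R,4S,5S)-6,6-diethoxy-4-[(triisopropylsilyloxy)methyl]-3-oxabicyclo[3.2.0]heptan-2-one
Conditions: hν (medium-pressure mercury lamp, quartz), 3 (10 equiv), Et2O, −20 °C
Reagents that add atoms: none
Why: Enone–alkene [2+2] photocycloaddition of the excited butenolide with the electron-rich ketene acetal should give the head-to-tail adduct (acetal carbon C4 on the β-carbon C5, CH2 = C3 on C2); the five-membered ring enforces the cis C2/C5 fusion and the C6 side chain sends the alkene to the opposite face, which sets C2 and C5.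

Step 3
Reactants: 4 (1R,4S,5S)-6,6-diethoxy-4-[(triisopropylsilyloxy)methyl]-3-oxabicyclo[3.2.0]heptan-2-one
Product: 5 (1R,4S,5S)-4-[(triisopropylsilyloxy)methyl]-3-oxabicyclo[3.2.0]heptane-2,6-dione
Conditions: TsOH·H2O (cat.), acetone/H2O (10:1), rt
Reagents that add atoms: water, O
Why: Acid-catalysed hydrolysis of the acyclic diethyl ketal frees the cyclobutanone while the lactone and the silyl ether are untouched.

Step 4
Reactants: 5 (1R,4S,5S)-4-[(triisopropylsilyloxy)methyl]-3-oxabicyclo[3.2.0]heptane-2,6-dione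
Product: 7 (1R,4S,5S)-2-oxo-4-[(triisopropylsilyloxy)methyl]-3-oxabicyclo[3.2.0]hept-6-en-6-yl trifluoromethanesulfonate, via potassium enolate 6 (not isolated)
Conditions: KN(SiMe3)2 (1.05 equiv), THF, −78 °C; then PhNTf2, −78 to −20 °C
Reagents that add atoms: N-phenylbis(trifluoromethanesulfonimide), O=S(=O)(N(c1ccccc1)S(=O)(=O)C(F)(F)F)C(F)(F)F
Why: Kinetic deprotonation should occur at the C3 methylene, because the ring-fusion C5–H would give a bridgehead-type enolate and the lactone α-hydrogen is far less acidic; O-sulfonylation of the enolate then gives the cyclobutenyl triflate (enol triflate formation).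

Step 5
Reactants: 7 (1R,4S,5S)-2-oxo-4-[(triisopropylsilyloxy)methyl]-3-oxabicyclo[3.2.0]hept-6-en-6-yl trifluoromethanesulfonate
Product: 8 (1R,4S,5R)-6-methyl-4-[(triisopropylsilyloxy)methyl]-3-oxabicyclo[3.2.0]hept-6-en-2-one
Conditions: MeZnCl (1.5 equiv), Pd(PPh3)4 (5 mol%), THF, 0 °C to rt
Reagents that add atoms: methylzinc chloride, C[Zn]Cl
Why: Negishi cross-coupling of the alkenyl triflate with the mild methylzinc reagent installs the C4 methyl group (C15) and completes the C3=C4 cyclobutene without touching the lactone or its allylic α-centre.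

Step 6
Reactants: 8 (1R,4S,5R)-6-methyl-4-[(triisopropylsilyloxy)methyl]-3-oxabicyclo[3.2.0]hept-6-en-2-one
Product: 9 (1R,4S,5R)-4-(hydroxymethyl)-6-methyl-3-oxabicyclo[3.2.0]hept-6-en-2-one
Conditions: Bu4NF, AcOH (1:1), THF, 0 °C to rt
Reagents that add atoms: none
Why: Fluoride-mediated desilylation, buffered with acetic acid so that the allylic lactone α-centre C2 is not epimerised, frees the C7 hydroxyl.

Step 7
Reactants: 9 (1R,4S,5R)-4-(hydroxymethyl)-6-methyl-3-oxabicyclo[3.2.0]hept-6-en-2-one
Product: 10 (1R,4S,5R)-6-methyl-2-oxo-3-oxabicyclo[3.2.0]hept-6-ene-4-carbaldehyde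
Conditions: Dess–Martin periodinane, NaHCO3, CH2Cl2, 0 °C to rt
Reagents that add atoms: none
Why: Dess–Martin oxidation under buffered, base-free conditions gives the α-acyloxy aldehyde (C7) without epimerising C6, and the aldehyde is used at once.

Step 8
Reactants: 10 (1R,4S,5R)-6-methyl-2-oxo-3-oxabicyclo[3.2.0]hept-6-ene-4-carbaldehyde; 11 2-[(4-methoxybenzyl)oxy]acetaldehyde
Product: 13 (1R,4S,5R)-4-[(1R,2S)-1,3-dihydroxy-2-[(4-methoxybenzyl)oxy]propyl]-6-methyl-3-oxabicyclo[3.2.0]hept-6-en-2-one, via aldol aldehyde 12 (not isolated)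
Conditions: D-proline (20 mol%), DMF, 4 °C, 11 (2 equiv) added over 24 h; then MeOH, NaBH4, 0 °C
Reagents that add atoms: none
Why: Proline-catalysed direct cross-aldol (enamine catalysis): the E-enamine of donor 11 adds to the α-branched acceptor 10, which cannot readily act as a donor, through the carboxylic-acid-hydrogen-bonded chair transition state, so D-proline fixes C8 in the configuration of the target with C7–OH anti, and borohydride reduction in the same flask prevents retro-aldol and epimerisation of 12.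

Step 9
Reactants: 13 (1R,4S,5R)-4-[(1R,2S)-1,3-dihydroxy-2-[(4-methoxybenzyl)oxy]propyl]-6-methyl-3-oxabicyclo[3.2.0]hept-6-en-2-one
Product: 14 bis(triethylsilyl) ether of 13 (C7–OSiEt3 and C9–OSiEt3)
Conditions: Et3SiOTf (2.5 equiv), 2,6-lutidine, CH2Cl2, −78 °C
Reagents that add atoms: triethylsilyl trifluoromethanesulfonate, CC[Si](CC)(CC)OS(=O)(=O)C(F)(F)F
Why: Exhaustive silylation with the silyl triflate gives the bis-TES ether, whose primary C9 ether can later be oxidised selectively while the secondary C7 ether stays as a labile late-stage mask.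

Step 10
Reactants: 14 bis(triethylsilyl) ether of 13
Product: 15 lactol of 14 (C1 hemiacetal)
Conditions: i-Bu2AlH (1.1 equiv), CH2Cl2, −78 °C
Reagents that add atoms: none
Why: i-Bu2AlH reduces the γ-lactone only to the lactol at −78 °C because the tetrahedral aluminium hemiacetal is stable until work-up.

Step 11
Reactants: 15 lactol of 14; 16 ethyl 2-bromo-2-(triphenylphosphoranylidene)acetate
Product: 18 ethyl (Z)-2-bromo-3-(cyclobutenyl)acrylate with free C6–OH (C14 ester and C10–Br and C1=C10 on C2; C5 carries C6H(OH)–C7H(OSiEt3)–C8H(OPMB)–C9H2OSiEt3), via hydroxy aldehyde 17 (not isolated)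
Conditions: PhCO2H (10 mol%), CH2Cl2, rt to 35 °C
Reagents that add atoms: none
Why: Wittig olefination of the ring-opened hydroxy aldehyde with the stabilised α-bromo ylide places the ester trans and therefore bromine cis to C2 (the geometry later needed for the ring Z-olefin C1=C10) and liberates C6–OH; it is run at or below 35 °C because the 3-formylcyclobutene tautomer 17 would open electrocyclically on stronger heating.

Step 12
Reactants: 18 ethyl (Z)-2-bromoacrylate with free C6–OH
Product: 19 (Z)-2-bromoallylic alcohol (C14–OH and C6–OH free)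
Conditions: i-Bu2AlH (3.2 equiv), CH2Cl2, −78 °C
Reagents that add atoms: none
Why: 1,2-Reduction of the enoate by i-Bu2AlH at low temperature gives the (Z)-2-bromoallylic alcohol without touching the C–Br bond or the olefin geometry.

Step 13
Reactants: 19 (Z)-2-bromoallylic alcohol
Product: 20 C14 tert-butyldiphenylsilyl ether of 19 (C6–OH free)
Conditions: t-BuPh2SiCl (1.05 equiv), imidazole, CH2Cl2, 0 °C
Reagents that add atoms: tert-butyl(chloro)diphenylsilane, CC(C)(C)[Si](Cl)(c1ccccc1)c1ccccc1
Why: The primary allylic hydroxyl is silylated far faster than the hindered secondary C6–OH (chemoselective silylation), which stays free for the acylation.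

Step 14
Reactants: 21 4-methoxybenzyl alcohol; 22 ethyl 2-(diethoxyphosphoryl)acrylate
Product: 23 ethyl 2-(diethoxyphosphoryl)-3-[(4-methoxybenzyl)oxy]propanoate (racemic)
Conditions: NaH (10 mol%), THF, 0 °C to rt
Reagents that add atoms: none
Why: Base-catalysed oxa-Michael addition of the benzylic alkoxide to the doubly activated acrylate gives the β-alkoxy phosphonoacetate that carries C11, C12 and C13 (as C13–OPMB).

Step 15
Reactants: 23 ethyl 2-(diethoxyphosphoryl)-3-[(4-methoxybenzyl)oxy]propanoate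
Product: 24 2-(diethoxyphosphoryl)-3-[(4-methoxybenzyl)oxy]propanoic acid (racemic)
Conditions: LiOH (1.2 equiv), THF/H2O, 0 °C; then 1 M HCl to pH 3
Reagents that add atoms: lithium hydroxide, [Li+].[OH-]
Why: Saponification of the carboxylic ethyl ester is much faster than that of the phosphonate esters, and working cold limits retro-Michael loss of the alkoxide.

Step 16
Reactants: 20 C14 tert-butyldiphenylsilyl ether; 24 2-(diethoxyphosphoryl)-3-[(4-methoxybenzyl)oxy]propanoic acid
Product: 25 C6 ester of 20 with acid 24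
Conditions: DCC, DMAP (10 mol%), CH2Cl2, 0 °C to rt
Reagents that add atoms: none
Why: Steglich esterification acylates the only free hydroxyl, C6–OH, with retention and places the future lactone carbonyl C12 on O6.

Step 17
Reactants: 25 C6 phosphonoacetate ester
Product: 27 C9 aldehyde (C7–OSiEt3 retained), via alkoxysulfonium chloride 26 (not isolated)
Conditions: (COCl)2, DMSO, CH2Cl2, −78 °C; 25, −78 to −40 °C; then Et3N, −78 to 0 °C
Reagents that add atoms: none
Why: Under Swern conditions a primary triethylsilyl ether is converted directly into the aldehyde through the alkoxysulfonium salt while the secondary TES ether and the TBDPS and PMB ethers survive, so C9 is unmasked without a separate deprotection.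

Step 18
Reactants: 27 C9 aldehyde
Product: 28 cyclooctadienol (eight-membered ring C1, C2, C5–C10 cis-fused to the cyclobutene; C9–OH trans to C8–OPMB)
Conditions: CrCl2 (12 equiv), NiCl2 (0.2 equiv), DMSO/THF (3:1), rt, 0.003 M, slow addition of 27
Reagents that add atoms: none
Why: Nozaki–Hiyama–Kishi closure: oxidative addition of zerovalent nickel to the alkenyl bromide with retention of geometry, transmetalation to trivalent chromium and addition to the C9 aldehyde close the eight-membered ring, with the cis-cyclobutene and the Z-alkenyl unit as turn elements; the C9 carbinol is expected trans to the C8 ether, the arrangement that keeps the chromium-bound oxygen and the C8 oxygen apart on the forming ring, although this is the least certain stereochemical call of the route.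

Step 19
Reactants: 28 cyclooctadienol
Product: 29 C9 tert-butyldimethylsilyl ether of 28
Conditions: t-BuMe2SiOTf, 2,6-lutidine, CH2Cl2, −78 °C
Reagents that add atoms: tert-butyldimethylsilyl trifluoromethanesulfonate, CC(C)(C)[Si](C)(C)OS(=O)(=O)C(F)(F)F
Why: Silyl triflate silylation protects the hindered allylic C9–OH with a group that outlasts the TES ether.

Step 20
Reactants: 29 C9 tert-butyldimethylsilyl ether
Product: 30 C7 alcohol
Conditions: PPTS (0.2 equiv), MeOH/CH2Cl2 (1:1), 0 °C
Reagents that add atoms: none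
Why: Acid-catalysed methanolysis removes the secondary TES ether much faster than the TBS and TBDPS ethers, and the hydroxy ester is taken on without delay to avoid 1,2-acyl migration from O6 to O7.

Step 21
Reactants: 30 C7 alcohol
Product: 31 C7 ketone (α-acyloxy ketone)
Conditions: Dess–Martin periodinane, NaHCO3, CH2Cl2, 0 °C to rt
Reagents that add atoms: none
Why: Dess–Martin oxidation gives the C7 ketone next to the phosphonoacetate ester under neutral conditions that leave the α-alkoxy centre C8 intact.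

Step 22
Reactants: 31 C7 ketone
Product: 32 cis-fused bicyclo[6.2.0] cyclobutene butenolide (6,12-olide with C7=C11, C13–OPMB, C8–OPMB, C9–OTBS, C14–OTBDPS)
Conditions: LiCl, i-Pr2NEt, MeCN, 0 °C to rt
Reagents that add atoms: none
Why: Intramolecular Horner–Wadsworth–Emmons olefination under the mild LiCl/amine conditions closes the five-membered butenolide faster than β-elimination of the C13 alkoxide or epimerisation at C8 can intervene, and the epimeric centre C11 becomes sp2.

Step 23
Reactants: 32 cis-fused bicyclo[6.2.0] cyclobutene butenolide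
Product: 33 (1Z,2E,4Z)-cyclodecatriene butenolide
Conditions: toluene (0.005 M, degassed), BHT (5 mol%), base-washed sealed tube, 140–160 °C
Reagents that add atoms: none
Why: Heating triggers a thermally allowed conrotatory 4π electrocyclic ring opening of the cyclobutene: the C2–C5 σ bond breaks, the C2=C3 and C4=C5 π bonds form, and the eight-membered carbocycle becomes the ten-membered ring C1–C10 by ring expansion through σ-bond cleavage, with no new σ bond and no cyclisation event. The closest known reaction type is the thermal opening of cis-bicyclo[6.2.0]dec-9-enes to cis,trans-cyclodeca-1,3-dienes. No stereocentre is created; C2 and C5 are destroyed, and because the two ring bonds at C2 and C5 are cis, conrotation must give one E and one Z olefin. The selectivity needed is the direction of conrotation: the bulky, conjugating trisubstituted alkenyl group (C1) on C2 should rotate outward (2E) and C6 on C5 inward (4Z), since the alternative would force the alkenyl group inward and place C6 cis to the C4 methyl group. The E geometry of the central olefin keeps the triene from 6π closure, and dilute, degassed, acid-free conditions at the lowest effective temperature limit [1,5]-hydrogen shifts.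

Step 24
Reactants: 33 (1Z,2E,4Z)-cyclodecatriene butenolide
Product: 34 (2R,3S,4S,5S)-2,3:4,5-bis-epoxide
Conditions: dimethyldioxirane (2.3 equiv, in acetone), CH2Cl2, −20 to 0 °C
Reagents that add atoms: dimethyldioxirane, CC1(C)OO1
Why: Epoxidation by dimethyldioxirane (concerted spiro oxygen transfer) should take the two electron-rich diene olefins and not the C1=C10 olefin (flanked by two silyloxy-bearing carbons) or the butenolide; with H6 held in the plane of the Z olefin by 1,3-allylic strain, the C7–C10 bridge covers one face of the E,Z-diene, so both oxygens are delivered to the open face, which corresponds to 2R,3S,4S,5S.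

Step 25
Reactants: 34 bis-epoxide
Product: 35 C9,C14-diol
Conditions: Bu4NF/AcOH (1:1, 4 equiv), THF, 0 °C to rt
Reagents that add atoms: none
Why: Fluoride cleaves the TBS and TBDPS ethers, and buffering with acetic acid protects the epoxides and the butenolide from base.

Step 26
Reactants: 35 C9,C14-diol
Product: 36 C14 3-methylbut-2-enoate (senecioate) with free C9–OH
Conditions: 3-methylbut-2-enoyl chloride (1.1 equiv), pyridine, CH2Cl2, −30 °C
Reagents that add atoms: 3-methylbut-2-enoyl chloride, CC(C)=CC(=O)Cl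
Why: Acylation with the acid chloride at low temperature selects the primary C14–OH over the hindered secondary C9–OH, and the weak base pyridine avoids deconjugation of the senecioyl unit through a vinylketene.

Step 27
Reactants: 37 (R)-(2-methyloxiran-2-yl)methanol
Product: 38 (S)-2-methyloxirane-2-carboxylic acid
Conditions: RuCl3 (2 mol%), NaIO4 (3 equiv), MeCN/EtOAc/H2O, 0 °C to rt
Reagents that add atoms: sodium periodate, [Na+].[O-]I(=O)(=O)=O; water, O
Why: RuO4-catalysed oxidation of the primary alcohol to the acid leaves the epoxide and its quaternary stereocentre untouched, the descriptor changing from R to S only through the priority switch.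

Step 28
Reactants: 36 C14 senecioate; 38 (S)-2-methyloxirane-2-carboxylic acid
Product: 40 C9 (S)-2-methylglycidate, via mixed anhydride 39 (not isolated)
Conditions: 2,4,6-trichlorobenzoyl chloride, Et3N, THF, 0 °C; then 36, DMAP, toluene, rt
Reagents that add atoms: none
Why: Yamaguchi esterification through the mixed anhydride acylates the hindered C9–OH with retention at C9 and at the glycidate centre, and the inert C8 PMB ether rules out acyl migration.

Step 29
Reactants: 40 C9 (S)-2-methylglycidate
Product: 41 C8,C13-diol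
Conditions: DDQ (3 equiv), CH2Cl2/pH 7 buffer (10:1), 0 °C
Reagents that add atoms: none
Why: Oxidative cleavage of both p-methoxybenzyl ethers by DDQ (benzylic hydride abstraction, then hydrolysis of the oxocarbenium ion) should spare the epoxides, the two enoates and the glycidate, the buffer protecting the allylic oxirane from acid.

Step 30
Reactants: 41 C8,C13-diol
Product: 42 target CNP0279449.1
Conditions: Ac2O, pyridine, DMAP (cat.), CH2Cl2, 0 °C
Reagents that add atoms: acetic anhydride, CC(=O)OC(C)=O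
Why: Pyridine/DMAP acetylation of the primary C13 and secondary C8 hydroxyls at low temperature is faster than acyl migration from O9 or translactonisation to the 8,12-olide, and completes the target.

**Compound list**

1 | (S)-5-(hydroxymethyl)furan-2(5H)-one | OC[C@H]1OC(=O)C=C1 | starting material
2 | (S)-5-[(triisopropylsilyloxy)methyl]furan-2(5H)-one | CC(C)[Si](C(C)C)(C(C)C)OC[C@H]1OC(=O)C=C1 | intermediate
3 | 1,1-diethoxyethene | C=C(OCC)OCC | starting material
4 | (1R,4S,5S)-6,6-diethoxy-4-[(triisopropylsilyloxy)methyl]-3-oxabicyclo[3.2.0]heptan-2-one | CC(C)[Si](C(C)C)(C(C)C)OC[C@H]1OC(=O)[C@@H]2CC(OCC)(OCC)[C@@H]21 | intermediate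
5 | (1R,4S,5S)-4-[(triisopropylsilyloxy)methyl]-3-oxabicyclo[3.2.0]heptane-2,6-dione | CC(C)[Si](C(C)C)(C(C)C)OC[C@H]1OC(=O)[C@@H]2CC(=O)[C@@H]21 | intermediate
6 | potassium enolate of 5 (C3=C4–OK) | CC(C)[Si](C(C)C)(C(C)C)OC[C@H]1OC(=O)[C@@H]2C=C([O-])[C@@H]21.[K+] | intermediate
7 | (1R,4S,5S)-2-oxo-4-[(triisopropylsilyloxy)methyl]-3-oxabicyclo[3.2.0]hept-6-en-6-yl trifluoromethanesulfonate | CC(C)[Si](C(C)C)(C(C)C)OC[C@H]1OC(=O)[C@@H]2C=C(OS(=O)(=O)C(F)(F)F)[C@@H]21 | intermediate
8 | (1R,4S,5R)-6-methyl-4-[(triisopropylsilyloxy)methyl]-3-oxabicyclo[3.2.0]hept-6-en-2-one | CC(C)[Si](C(C)C)(C(C)C)OC[C@H]1OC(=O)[C@@H]2C=C(C)[C@@H]21 | intermediate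
9 | (1R,4S,5R)-4-(hydroxymethyl)-6-methyl-3-oxabicyclo[3.2.0]hept-6-en-2-one | OC[C@H]1OC(=O)[C@@H]2C=C(C)[C@@H]21 | intermediate
10 | (1R,4S,5R)-6-methyl-2-oxo-3-oxabicyclo[3.2.0]hept-6-ene-4-carbaldehyde | O=C[C@H]1OC(=O)[C@@H]2C=C(C)[C@@H]21 | intermediate
11 | 2-[(4-methoxybenzyl)oxy]acetaldehyde | O=CCOCc1ccc(OC)cc1 | starting material
12 | (2R,3R)-3-hydroxy-2-[(4-methoxybenzyl)oxy]-3-[(1R,4S,5R)-6-methyl-2-oxo-3-oxabicyclo[3.2.0]hept-6-en-4-yl]propanal | O=C[C@H](OCc1ccc(OC)cc1)[C@H](O)[C@H]1OC(=O)[C@@H]2C=C(C)[C@@H]21 | intermediate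
13 | (1R,4S,5R)-4-[(1R,2S)-1,3-dihydroxy-2-[(4-methoxybenzyl)oxy]propyl]-6-methyl-3-oxabicyclo[3.2.0]hept-6-en-2-one | OC[C@H](OCc1ccc(OC)cc1)[C@H](O)[C@H]1OC(=O)[C@@H]2C=C(C)[C@@H]21 | intermediate
14 | bis(triethylsilyl) ether of 13 (C7 and C9) | CC[Si](CC)(CC)OC[C@H](OCc1ccc(OC)cc1)[C@H](O[Si](CC)(CC)CC)[C@H]1OC(=O)[C@@H]2C=C(C)[C@@H]21 | intermediate
15 | lactol of 14 (C1 hemiacetal, anomeric mixture) | CC[Si](CC)(CC)OC[C@H](OCc1ccc(OC)cc1)[C@H](O[Si](CC)(CC)CC)[C@H]1OC(O)[C@@H]2C=C(C)[C@@H]21 | intermediate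
16 | ethyl 2-bromo-2-(triphenylphosphoranylidene)acetate | CCOC(=O)C(Br)=P(c1ccccc1)(c1ccccc1)c1ccccc1 | starting material
17 | ring-opened hydroxy aldehyde tautomer of 15 (C1 aldehyde on C2, free C6–OH) | O=C[C@@H]1C=C(C)[C@@H]1[C@H](O)[C@@H](O[Si](CC)(CC)CC)[C@@H](OCc1ccc(OC)cc1)CO[Si](CC)(CC)CC | intermediate
18 | ethyl (Z)-2-bromoacrylate on C2 of the cis-disubstituted methylcyclobutene, free C6–OH | CCOC(=O)/C(Br)=C/[C@@H]1C=C(C)[C@@H]1[C@H](O)[C@@H](O[Si](CC)(CC)CC)[C@@H](OCc1ccc(OC)cc1)CO[Si](CC)(CC)CC | intermediate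
19 | (Z)-2-bromoallylic alcohol (C14–OH and C6–OH free) | OC/C(Br)=C/[C@@H]1C=C(C)[C@@H]1[C@H](O)[C@@H](O[Si](CC)(CC)CC)[C@@H](OCc1ccc(OC)cc1)CO[Si](CC)(CC)CC | intermediate
20 | C14 tert-butyldiphenylsilyl ether of 19 | CC(C)(C)[Si](c1ccccc1)(c1ccccc1)OC/C(Br)=C/[C@@H]1C=C(C)[C@@H]1[C@H](O)[C@@H](O[Si](CC)(CC)CC)[C@@H](OCc1ccc(OC)cc1)CO[Si](CC)(CC)CC | intermediate
21 | 4-methoxybenzyl alcohol | COc1ccc(CO)cc1 | starting material
22 | ethyl 2-(diethoxyphosphoryl)acrylate | CCOC(=O)C(=C)P(=O)(OCC)OCC | starting material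
23 | ethyl 2-(diethoxyphosphoryl)-3-[(4-methoxybenzyl)oxy]propanoate (racemic) | CCOC(=O)C(COCc1ccc(OC)cc1)P(=O)(OCC)OCC | intermediate
24 | 2-(diethoxyphosphoryl)-3-[(4-methoxybenzyl)oxy]propanoic acid (racemic) | OC(=O)C(COCc1ccc(OC)cc1)P(=O)(OCC)OCC | intermediate
25 | C6 ester of 20 with acid 24 (C11 epimers) | CC(C)(C)[Si](c1ccccc1)(c1ccccc1)OC/C(Br)=C/[C@@H]1C=C(C)[C@@H]1[C@H](OC(=O)C(COCc1ccc(OC)cc1)P(=O)(OCC)OCC)[C@@H](O[Si](CC)(CC)CC)[C@@H](OCc1ccc(OC)cc1)CO[Si](CC)(CC)CC | intermediate
26 | C9 alkoxydimethylsulfonium chloride from 25 | CC(C)(C)[Si](c1ccccc1)(c1ccccc1)OC/C(Br)=C/[C@@H]1C=C(C)[C@@H]1[C@H](OC(=O)C(COCc1ccc(OC)cc1)P(=O)(OCC)OCC)[C@@H](O[Si](CC)(CC)CC)[C@@H](OCc1ccc(OC)cc1)CO[S+](C)C.[Cl-] | intermediate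
27 | C9 aldehyde (C7–OSiEt3, C8–OPMB, C6 phosphonoacetate, alkenyl bromide) | CC(C)(C)[Si](c1ccccc1)(c1ccccc1)OC/C(Br)=C/[C@@H]1C=C(C)[C@@H]1[C@H](OC(=O)C(COCc1ccc(OC)cc1)P(=O)(OCC)OCC)[C@@H](O[Si](CC)(CC)CC)[C@@H](OCc1ccc(OC)cc1)C=O | intermediate
28 | cyclooctadienol: cis-bicyclo[6.2.0]deca-diene with C9–OH trans to C8–OPMB | CC[Si](CC)(CC)O[C@H]1[C@@H](OCc3ccc(OC)cc3)[C@H](O)/C(CO[Si](c3ccccc3)(c3ccccc3)C(C)(C)C)=C\[C@@H]2C=C(C)[C@@H]2[C@@H]1OC(=O)C(COCc1ccc(OC)cc1)P(=O)(OCC)OCC | intermediate
29 | C9 tert-butyldimethylsilyl ether of 28 | CC[Si](CC)(CC)O[C@H]1[C@@H](OCc3ccc(OC)cc3)[C@H](O[Si](C)(C)C(C)(C)C)/C(CO[Si](c3ccccc3)(c3ccccc3)C(C)(C)C)=C\[C@@H]2C=C(C)[C@@H]2[C@@H]1OC(=O)C(COCc1ccc(OC)cc1)P(=O)(OCC)OCC | intermediate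
30 | C7 alcohol from 29 | O[C@H]1[C@@H](OCc3ccc(OC)cc3)[C@H](O[Si](C)(C)C(C)(C)C)/C(CO[Si](c3ccccc3)(c3ccccc3)C(C)(C)C)=C\[C@@H]2C=C(C)[C@@H]2[C@@H]1OC(=O)C(COCc1ccc(OC)cc1)P(=O)(OCC)OCC | intermediate
31 | C7 ketone | O=C1[C@@H](OCc3ccc(OC)cc3)[C@H](O[Si](C)(C)C(C)(C)C)/C(CO[Si](c3ccccc3)(c3ccccc3)C(C)(C)C)=C\[C@@H]2C=C(C)[C@@H]2[C@@H]1OC(=O)C(COCc1ccc(OC)cc1)P(=O)(OCC)OCC | intermediate
32 | cis-fused cyclobutene on the eight-membered butenolide (key-step precursor; C8–OPMB, C13–OPMB, C9–OTBS, C14–OTBDPS) | COc4ccc(cc4)COCC1=C2[C@@H](OCc4ccc(OC)cc4)[C@H](O[Si](C)(C)C(C)(C)C)/C(CO[Si](c4ccccc4)(c4ccccc4)C(C)(C)C)=C\[C@@H]3C=C(C)[C@@H]3[C@@H]2OC1=O | intermediate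
33 | (1Z,2E,4Z)-cyclodecatriene butenolide (key-step product) | COc4ccc(cc4)COCC1=C2[C@@H](OCc4ccc(OC)cc4)[C@H](O[Si](C)(C)C(C)(C)C)/C(CO[Si](c4ccccc4)(c4ccccc4)C(C)(C)C)=C\C=C\C(C)=C/[C@@H]2OC1=O | intermediate
34 | (2R,3S,4S,5S)-2,3:4,5-bis-epoxide of 33 | COc4ccc(cc4)COCC1=C2[C@@H](OCc4ccc(OC)cc4)[C@H](O[Si](C)(C)C(C)(C)C)/C(CO[Si](c4ccccc4)(c4ccccc4)C(C)(C)C)=C\[C@H]3O[C@@H]3[C@@]3(C)O[C@H]3[C@@H]2OC1=O | intermediate
35 | C9,C14-diol | COc4ccc(cc4)COCC1=C2[C@@H](OCc4ccc(OC)cc4)[C@H](O)/C(CO)=C\[C@H]3O[C@@H]3[C@@]3(C)O[C@H]3[C@@H]2OC1=O | intermediate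
36 | C14 senecioate with free C9–OH | COc4ccc(cc4)COCC1=C2[C@@H](OCc4ccc(OC)cc4)[C@H](O)/C(COC(=O)C=C(C)C)=C\[C@H]3O[C@@H]3[C@@]3(C)O[C@H]3[C@@H]2OC1=O | intermediate
37 | (R)-(2-methyloxiran-2-yl)methanol | OC[C@]1(C)CO1 | starting material
38 | (S)-2-methyloxirane-2-carboxylic acid | OC(=O)[C@]1(C)CO1 | intermediate
39 | (S)-2-methyloxirane-2-carboxylic 2,4,6-trichlorobenzoic anhydride | O=C(OC(=O)c1c(Cl)cc(Cl)cc1Cl)[C@]1(C)CO1 | intermediate
40 | C9 (S)-2-methylglycidate, C14 senecioate, C8/C13 bis-PMB ether | COc4ccc(cc4)COCC1=C2[C@@H](OCc4ccc(OC)cc4)[C@H](OC(=O)[C@]3(C)CO3)/C(COC(=O)C=C(C)C)=C\[C@H]3O[C@@H]3[C@@]3(C)O[C@H]3[C@@H]2OC1=O | intermediate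
41 | C8,C13-diol | OCC1=C2[C@@H](O)[C@H](OC(=O)[C@]3(C)CO3)/C(COC(=O)C=C(C)C)=C\[C@H]3O[C@@H]3[C@@]3(C)O[C@H]3[C@@H]2OC1=O | intermediate
42 | CNP0279449.1 | CC(=O)OCC1=C2[C@@H](OC(C)=O)[C@H](OC(=O)[C@]3(C)CO3)/C(COC(=O)C=C(C)C)=C\[C@H]3O[C@@H]3[C@@]3(C)O[C@H]3[C@@H]2OC1=O | target

**Step count and risks**

Total step count: 30 (steps 14, 15 and 27 prepare the two side reagents). Longest linear sequence: 27 steps (1–13, 16–26, 28–30).

The three steps most likely to fail:

Step 23 (ring expansion). What may go wrong is incomplete control over the direction of conrotation (the alkenyl group turning inward, giving the 2Z,4E isomer), or a [1,5]-hydrogen shift of the butenolide-activated H6 in the product at the temperature the opening needs. The fallback moves the ring expansion ahead of the butenolide annulation, so that the cyclobutene opens in a carbocycle whose C6 and C7 are still sp3 and whose H6 is not activated. It sets out from 29, which is heated in degassed toluene (140–160 °C) to the ten-membered triene phosphonoacetate F1. PPTS in MeOH then removes the TES ether to give the C7 alcohol F2, and Dess–Martin oxidation gives the C7 ketone F3. Intramolecular Horner–Wadsworth–Emmons reaction of F3 (LiCl, i-Pr2NEt, MeCN) closes the butenolide on the ten-membered ring and rejoins the route at 33.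

Step 18 (ring closure). What may go wrong is poor or reversed facial selectivity at C9, since an open-chain α-alkoxy aldehyde would favour the cis C8/C9 arrangement. The fallback replaces substrate-controlled C–C bond formation by reagent-controlled reduction. It sets out from 28 obtained as an epimer mixture: Dess–Martin oxidation gives the cross-conjugated cyclooctadienone F4, and CBS reduction ((R)-2-methyl-CBS-oxazaborolidine, catecholborane, toluene, −78 °C) returns the single C9 alcohol 28. In that reduction the trisubstituted alkenyl branch acts as the large group.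

Step 24 (double epoxidation). What may go wrong is poor facial selectivity at one of the two diene olefins, or competing attack at C1=C10. The fallback replaces substrate control by reagent control in two stages and sets out from 33. Shi epoxidation with the L-fructose-derived ketone (KHSO5, K2CO3, MeCN/H2O, 0 °C) should epoxidise the electron-rich trisubstituted C4=C5 olefin on the required face to the 4,5-monoepoxide F5. Shi epoxidation with the D-fructose-derived ketone, for which the spiro transition-state model predicts the 2R,3S oxirane from the E olefin, then rejoins the route at 34.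

Further compounds
F1 | step 23 | ten-membered (1Z,2E,4Z)-triene phosphonoacetate from thermolysis of 29 | CC[Si](CC)(CC)O[C@H]1[C@@H](OCc3ccc(OC)cc3)[C@H](O[Si](C)(C)C(C)(C)C)/C(CO[Si](c3ccccc3)(c3ccccc3)C(C)(C)C)=C\C=C\C(C)=C/[C@@H]1OC(=O)C(COCc1ccc(OC)cc1)P(=O)(OCC)OCC
F2 | step 23 | C7 alcohol of the ten-membered triene | O[C@H]1[C@@H](OCc3ccc(OC)cc3)[C@H](O[Si](C)(C)C(C)(C)C)/C(CO[Si](c3ccccc3)(c3ccccc3)C(C)(C)C)=C\C=C\C(C)=C/[C@@H]1OC(=O)C(COCc1ccc(OC)cc1)P(=O)(OCC)OCC
F3 | step 23 | C7 ketone of the ten-membered triene | O=C1[C@@H](OCc3ccc(OC)cc3)[C@H](O[Si](C)(C)C(C)(C)C)/C(CO[Si](c3ccccc3)(c3ccccc3)C(C)(C)C)=C\C=C\C(C)=C/[C@@H]1OC(=O)C(COCc1ccc(OC)cc1)P(=O)(OCC)OCC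
F4 | step 18 | cyclooctadienone (C9 ketone of 28) | CC[Si](CC)(CC)O[C@H]1[C@@H](OCc3ccc(OC)cc3)C(=O)/C(CO[Si](c3ccccc3)(c3ccccc3)C(C)(C)C)=C\[C@@H]2C=C(C)[C@@H]2[C@@H]1OC(=O)C(COCc1ccc(OC)cc1)P(=O)(OCC)OCC
F5 | step 24 | (4R,5S)-4,5-monoepoxide of 33 | COc4ccc(cc4)COCC1=C2[C@@H](OCc4ccc(OC)cc4)[C@H](O[Si](C)(C)C(C)(C)C)/C(CO[Si](c4ccccc4)(c4ccccc4)C(C)(C)C)=C\C=C\[C@@]3(C)O[C@H]3[C@@H]2OC1=O
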